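Selaginellin is disconnected at the exocyclic C=C of its quinone methide and at the bond between the methide carbon and C1 of ring A (the benzene carrying the C2 4-hydroxyphenyl, the C5 CH2OH and the C6 arylethynyl group). The diarylmethylene–cyclohexadienone is read as the olefin of a diarylketene and one carbonyl of p-benzoquinone, and ring A sits on a carbonyl carbon from which it can shift. One thermal operation on an α-aryl-α-diazo ketone (ring A–CO–C(N2)–aryl, phenols as MOM ethers, the benzylic alcohol as a TBS ether) gives Wolff rearrangement, ketene–quinone cycloaddition and CO2 loss, so no carbinol is ionised beside the alkyne.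

Key step: step 11

Remark: the primary benzylic alcohol is carried as a TBS ether, not as an alkyl MOM ether, so that the last step needs only dilute acid; compounds 1, 5, 8 and 16 are taken as catalogue chemicals.

Shorthand in names: ArA = 4-{[(tert-butyldimethylsilyl)oxy]methyl}-4'-(methoxymethoxy)-3-{[4-(methoxymethoxy)phenyl]ethynyl}biphenyl-2-yl, that is ring A bonded through C1, with 4-(methoxymethoxy)phenyl at C2, CH2OTBS at C5 and [4-(methoxymethoxy)phenyl]ethynyl at C6.

Step 1
Reactants: 1 (2-bromo-4-chlorophenyl)methanol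
Product: 2 tert-butyl[(2-bromo-4-chlorobenzyl)oxy]dimethylsilane
Conditions: TBSCl, imidazole, DMF, rt
Reagents that add atoms: tert-butyldimethylsilyl chloride, CC(C)(C)[Si](C)(C)Cl
Why: Imidazole-promoted silylation of a primary alcohol gives a silyl ether that should survive the amide base, both couplings, the Grignard step and the thermolysis, and leaves in dilute acid at the end.

Step 2
Reactants: 2 tert-butyl[(2-bromo-4-chlorobenzyl)oxy]dimethylsilane
Product: 4 2-bromo-3-{[(tert-butyldimethylsilyl)oxy]methyl}-6-chlorobenzaldehyde, via aryllithium 3 (not isolated)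
Conditions: LiN(iPr)2, THF, −78 °C; DMF, −78 → −40 °C; aq. NH4Cl
Reagents that add atoms: N,N-dimethylformamide, CN(C)C=O
Why: Directed ortho-lithiation removes the one ring hydrogen flanked by Br and Cl, by far the most acidic, without halogen–metal exchange or aryne formation at −78 °C, and the aryllithium is formylated by DMF (Bouveault formylation).

Step 3
Reactants: 5 4-(methoxymethoxy)benzaldehyde
Product: 6 1-ethynyl-4-(methoxymethoxy)benzene
Conditions: dimethyl (1-diazo-2-oxopropyl)phosphonate, K2CO3, MeOH, rt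
Reagents that add atoms: dimethyl (1-diazo-2-oxopropyl)phosphonate, COP(=O)(OC)C(=[N+]=[N-])C(C)=O
Why: Ohira–Bestmann (Seyferth–Gilbert) homologation converts an aromatic aldehyde into the terminal alkyne under mild carbonate conditions to which the aryl MOM ether is inert.

Step 4
Reactants: 4 2-bromo-3-{[(tert-butyldimethylsilyl)oxy]methyl}-6-chlorobenzaldehyde; 6 1-ethynyl-4-(methoxymethoxy)benzene
Product: 7 3-{[(tert-butyldimethylsilyl)oxy]methyl}-6-chloro-2-{[4-(methoxymethoxy)phenyl]ethynyl}benzaldehyde
Conditions: Pd(PPh3)2Cl2 (cat.), CuI (cat.), Et3N, THF, 60 °C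
Reagents that add atoms: none
Why: Sonogashira coupling should occur only at the C–Br bond, which the ortho formyl group activates towards zerovalent palladium, while the C–Cl bond is inert to a triphenylphosphine catalyst at this temperature.

Step 5
Reactants: 7 3-{[(tert-butyldimethylsilyl)oxy]methyl}-6-chloro-2-{[4-(methoxymethoxy)phenyl]ethynyl}benzaldehyde; 8 [4-(methoxymethoxy)phenyl]boronic acid
Product: 9 ArA–CHO (4-{[(tert-butyldimethylsilyl)oxy]methyl}-4'-(methoxymethoxy)-3-{[4-(methoxymethoxy)phenyl]ethynyl}biphenyl-2-carbaldehyde)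
Conditions: Pd(OAc)2 (cat.), SPhos, K3PO4, PhMe/H2O, 90 °C
Reagents that add atoms: none
Why: Suzuki–Miyaura coupling of a formyl-activated aryl chloride that has only one ortho substituent is routine with the electron-rich biarylphosphine SPhos, and the internal alkyne, aldehyde, MOM and TBS groups tolerate aqueous phosphate.

Step 6
Reactants: 5 4-(methoxymethoxy)benzaldehyde
Product: 10 [4-(methoxymethoxy)phenyl]methanol
Conditions: NaBH4, MeOH, 0 °C
Reagents that add atoms: none
Why: Borohydride reduction of an aromatic aldehyde gives the benzylic alcohol without touching the acetal.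

Step 7
Reactants: 10 [4-(methoxymethoxy)phenyl]methanol
Product: 11 1-(chloromethyl)-4-(methoxymethoxy)benzene
Conditions: NCS, PPh3, CH2Cl2, 0 °C → rt
Reagents that add atoms: N-chlorosuccinimide, ClN1C(=O)CCC1=O
Why: Appel-type chlorination (chlorophosphonium activation, then SN2 by chloride) is neutral and should spare the acid-labile MOM ether.

Step 8
Reactants: 11 1-(chloromethyl)-4-(methoxymethoxy)benzene; 9 ArA–CHO
Product: 13 rac-1-ArA-2-[4-(methoxymethoxy)phenyl]ethanol, via benzylmagnesium chloride 12 (not isolated)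
Conditions: Mg, THF, 0 °C (dilute, slow addition of 11); then 9, −78 → 0 °C; aq. NH4Cl
Reagents that add atoms: none
Why: Grignard addition of a benzylic magnesium chloride to a non-enolisable aromatic aldehyde should give the secondary alcohol, whose new carbinol stereocentre forms as a racemate and is removed by the oxidation in step 9.

Step 9
Reactants: 13 rac-1-ArA-2-[4-(methoxymethoxy)phenyl]ethanol
Product: 14 1-ArA-2-[4-(methoxymethoxy)phenyl]ethanone
Conditions: Dess–Martin periodinane, pyridine, CH2Cl2, 0 °C → rt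
Reagents that add atoms: none
Why: Dess–Martin oxidation converts the hindered secondary benzylic alcohol into the ketone under buffered conditions that leave the alkyne, MOM and TBS groups alone.

Step 10
Reactants: 14 1-ArA-2-[4-(methoxymethoxy)phenyl]ethanone
Product: 15 2-diazo-1-ArA-2-[4-(methoxymethoxy)phenyl]ethanone
Conditions: p-ABSA, DBU, MeCN, 0 °C → rt
Reagents that add atoms: 4-acetamidobenzenesulfonyl azide, CC(=O)Nc1ccc(cc1)S(=O)(=O)N=[N+]=[N-]
Why: Regitz diazo transfer to the doubly activated (benzylic and α-keto) methylene of a deoxybenzoin is the standard access to α-aryl-α-diazo ketones, and the methylene lies on the open side of the hindered carbonyl.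

Step 11
Reactants: 15 2-diazo-1-ArA-2-[4-(methoxymethoxy)phenyl]ethanone; 16 p-benzoquinone
Product: 19 4-{ArA[4-(methoxymethoxy)phenyl]methylidene}cyclohexa-2,5-dien-1-one, via diarylketene 17 (not isolated), via spiro-β-lactone 18 (not isolated)
Conditions: PhMe, 110 °C, slow addition of 15 to 16 (5 equiv), then 110 °C until CO2 loss ends
Reagents that add atoms: none
Why: Heating expels N2 from the α-diazo ketone and ring A shifts with its bonding pair from the carbonyl carbon to the diazo carbon (Wolff rearrangement), which makes the C1–C(methide) bond and gives diarylketene 17. The ketene C=C then adds across one C=O of the quinone in a [2+2] cycloaddition (quinone oxygen to the ketene carbonyl carbon, quinone carbon to the diaryl carbon) to give spiro-β-lactone 18, and thermal cycloreversion releases CO2 and leaves the exocyclic C=C of the quinone methide. The closest known reactions are the thermolysis of 2-diazo-1,2-diarylethanones to diarylketenes and the olefination of p-benzoquinone by diphenylketene (Staudinger ketene cycloaddition followed by β-lactone decarboxylation). No ring is kept: the oxetanone closes by cycloaddition and opens again on CO2 loss, the quaternary carbon of 18 forms as a racemate and becomes sp2, and the dienone is symmetric, so the product has no stereo element. The step needs chemoselectivity, that is aryl migration ahead of carbene capture by the C6 alkyne, and ketene trapping by a quinone carbonyl ahead of dimerisation, attack on the alkyne or a second olefination; slow addition of 15 into hot excess quinone, the twisted ketene flanked at C2 and C6, and the fact that ring A is the only group on the carbonyl carbon should secure this.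

Step 12
Reactants: 19 4-{ArA[4-(methoxymethoxy)phenyl]methylidene}cyclohexa-2,5-dien-1-one
Product: 20 selaginellin
Conditions: 3 M aq. HCl, THF, 40 °C
Reagents that add atoms: none
Why: Acid hydrolysis cleaves the three aryl MOM acetals and the primary TBS ether, while the quinone methide is only reversibly protonated to a stabilised triarylmethyl cation in dilute acid and should return on neutralisation.

Compound list
1 | (2-bromo-4-chlorophenyl)methanol | OCc1ccc(Cl)cc1Br | starting material
2 | tert-butyl[(2-bromo-4-chlorobenzyl)oxy]dimethylsilane | CC(C)(C)[Si](C)(C)OCc1ccc(Cl)cc1Br | intermediate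
3 | (2-bromo-6-chloro-3-{[(tert-butyldimethylsilyl)oxy]methyl}phenyl)lithium | [Li]c1c(Cl)ccc(CO[Si](C)(C)C(C)(C)C)c1Br | intermediate
4 | 2-bromo-3-{[(tert-butyldimethylsilyl)oxy]methyl}-6-chlorobenzaldehyde | O=Cc1c(Cl)ccc(CO[Si](C)(C)C(C)(C)C)c1Br | intermediate
5 | 4-(methoxymethoxy)benzaldehyde | COCOc1ccc(C=O)cc1 | starting material
6 | 1-ethynyl-4-(methoxymethoxy)benzene | COCOc1ccc(C#C)cc1 | intermediate
7 | 3-{[(tert-butyldimethylsilyl)oxy]methyl}-6-chloro-2-{[4-(methoxymethoxy)phenyl]ethynyl}benzaldehyde | O=Cc1c(Cl)ccc(CO[Si](C)(C)C(C)(C)C)c1C#Cc1ccc(OCOC)cc1 | intermediate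
8 | [4-(methoxymethoxy)phenyl]boronic acid | COCOc1ccc(B(O)O)cc1 | starting material
9 | ArA–CHO, 4-{[(tert-butyldimethylsilyl)oxy]methyl}-4'-(methoxymethoxy)-3-{[4-(methoxymethoxy)phenyl]ethynyl}biphenyl-2-carbaldehyde | O=Cc1c(-c2ccc(OCOC)cc2)ccc(CO[Si](C)(C)C(C)(C)C)c1C#Cc1ccc(OCOC)cc1 | intermediate
10 | [4-(methoxymethoxy)phenyl]methanol | COCOc1ccc(CO)cc1 | intermediate
11 | 1-(chloromethyl)-4-(methoxymethoxy)benzene | COCOc1ccc(CCl)cc1 | intermediate
12 | [4-(methoxymethoxy)benzyl]magnesium chloride | COCOc1ccc(C[Mg]Cl)cc1 | intermediate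
13 | rac-1-ArA-2-[4-(methoxymethoxy)phenyl]ethanol (racemic at the carbinol carbon) | OC(Cc1ccc(OCOC)cc1)c1c(-c2ccc(OCOC)cc2)ccc(CO[Si](C)(C)C(C)(C)C)c1C#Cc1ccc(OCOC)cc1 | intermediate
14 | 1-ArA-2-[4-(methoxymethoxy)phenyl]ethanone | O=C(Cc1ccc(OCOC)cc1)c1c(-c2ccc(OCOC)cc2)ccc(CO[Si](C)(C)C(C)(C)C)c1C#Cc1ccc(OCOC)cc1 | intermediate
15 | 2-diazo-1-ArA-2-[4-(methoxymethoxy)phenyl]ethanone | O=C(C(=[N+]=[N-])c1ccc(OCOC)cc1)c1c(-c2ccc(OCOC)cc2)ccc(CO[Si](C)(C)C(C)(C)C)c1C#Cc1ccc(OCOC)cc1 | intermediate
16 | p-benzoquinone | O=C1C=CC(=O)C=C1 | starting material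
17 | 2-ArA-2-[4-(methoxymethoxy)phenyl]ethenone (diarylketene) | O=C=C(c1ccc(OCOC)cc1)c1c(-c2ccc(OCOC)cc2)ccc(CO[Si](C)(C)C(C)(C)C)c1C#Cc1ccc(OCOC)cc1 | intermediate
18 | rac-3-ArA-3-[4-(methoxymethoxy)phenyl]-1-oxaspiro[3.5]nona-5,8-diene-2,7-dione (racemic at C3) | O=C1OC2(C=CC(=O)C=C2)C1(c1ccc(OCOC)cc1)c1c(-c2ccc(OCOC)cc2)ccc(CO[Si](C)(C)C(C)(C)C)c1C#Cc1ccc(OCOC)cc1 | intermediate
19 | 4-{ArA[4-(methoxymethoxy)phenyl]methylidene}cyclohexa-2,5-dien-1-one (tris-O-MOM, O-TBS selaginellin) | O=C1C=CC(=C(c2ccc(OCOC)cc2)c2c(-c3ccc(OCOC)cc3)ccc(CO[Si](C)(C)C(C)(C)C)c2C#Cc2ccc(OCOC)cc2)C=C1 | intermediate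
20 | selaginellin | O=C1C=CC(=C(c2ccc(O)cc2)c2c(-c3ccc(O)cc3)ccc(CO)c2C#Cc2ccc(O)cc2)C=C1 | target

Total step count: 12. Longest linear sequence: 9 steps (steps 1, 2, 4, 5, 8, 9, 10, 11 and 12, from 1 to 20).

Steps most likely to fail

Step 11. After loss of N2 the carbene, or the ketene formed from it, may be captured by the neighbouring C6 alkyne or by a quinone C=C instead of undergoing aryl migration and carbonyl cycloaddition. The hindered ketene may also add to the quinone too slowly, or the lactone may not lose CO2 cleanly. The fallback is the classical carbinol route to a quinone methide; it sets out from 9 and comes back at 20. 1-Bromo-4-(methoxymethoxy)benzene (catalogue compound, COCOc1ccc(Br)cc1) is treated with n-BuLi in THF at −78 °C to give [4-(methoxymethoxy)phenyl]lithium F1, which should add to 9 to give the racemic diaryl carbinol ArA-[4-(methoxymethoxy)phenyl]methanol F2. Dess–Martin oxidation should give the diaryl ketone ArA-[4-(methoxymethoxy)phenyl]methanone F3, and a second addition of F1 the triaryl carbinol ArA-bis[4-(methoxymethoxy)phenyl]methanol F4. 3 M aq. HCl in THF should then remove the three MOM groups and the TBS group and ionise the carbinol, which loses water to give 20.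

Step 10. Under DBU the enolate may close onto the ortho alkyne through carbon or oxygen before it takes up the azide, or the transfer may stall. The fallback avoids enolate chemistry and makes the diazo group by dehydrogenation of a hydrazone; it sets out from 14 and comes back at 15. Riley oxidation of 14 with SeO2 in pyridine at 90 °C should give the 1,2-diketone 1-ArA-2-[4-(methoxymethoxy)phenyl]ethane-1,2-dione F5. Hydrazine hydrate (1 equiv, EtOH, rt) should condense with the unhindered carbonyl next to the 4-(methoxymethoxy)phenyl group to give the monohydrazone 2-hydrazinylidene-1-ArA-2-[4-(methoxymethoxy)phenyl]ethanone F6. Activated MnO2 in CH2Cl2 should dehydrogenate F6 to 15.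

Step 8. Wurtz homocoupling during formation of the electron-rich benzylic Grignard reagent may leave too little nucleophile, and addition to the doubly ortho-substituted aldehyde may be slow. The fallback uses a sulfonyl-stabilised benzyl anion; it sets out from 11 and 9 and comes back at 14. PhSO2Na in DMF should convert 11 into 1-(methoxymethoxy)-4-[(phenylsulfonyl)methyl]benzene F7. n-BuLi (THF, −78 °C) gives {[4-(methoxymethoxy)phenyl](phenylsulfonyl)methyl}lithium F8, which should add to 9 to give the β-hydroxy sulfone 1-ArA-2-[4-(methoxymethoxy)phenyl]-2-(phenylsulfonyl)ethanol F9 as a mixture of diastereomers. Dess–Martin oxidation should give the β-keto sulfone 1-ArA-2-[4-(methoxymethoxy)phenyl]-2-(phenylsulfonyl)ethanone F10. Reductive desulfonylation with Zn dust and aq. NH4Cl in THF should return 14.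

Further compounds
F1 | step 11 | [4-(methoxymethoxy)phenyl]lithium | [Li]c1ccc(OCOC)cc1
F2 | step 11 | rac-ArA-[4-(methoxymethoxy)phenyl]methanol | OC(c1ccc(OCOC)cc1)c1c(-c2ccc(OCOC)cc2)ccc(CO[Si](C)(C)C(C)(C)C)c1C#Cc1ccc(OCOC)cc1
F3 | step 11 | ArA-[4-(methoxymethoxy)phenyl]methanone | O=C(c1ccc(OCOC)cc1)c1c(-c2ccc(OCOC)cc2)ccc(CO[Si](C)(C)C(C)(C)C)c1C#Cc1ccc(OCOC)cc1
F4 | step 11 | ArA-bis[4-(methoxymethoxy)phenyl]methanol | OC(c1ccc(OCOC)cc1)(c1ccc(OCOC)cc1)c1c(-c2ccc(OCOC)cc2)ccc(CO[Si](C)(C)C(C)(C)C)c1C#Cc1ccc(OCOC)cc1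
F5 | step 10 | 1-ArA-2-[4-(methoxymethoxy)phenyl]ethane-1,2-dione | O=C(C(=O)c1ccc(OCOC)cc1)c1c(-c2ccc(OCOC)cc2)ccc(CO[Si](C)(C)C(C)(C)C)c1C#Cc1ccc(OCOC)cc1
F6 | step 10 | 2-hydrazinylidene-1-ArA-2-[4-(methoxymethoxy)phenyl]ethanone (C=N geometry not fixed) | NN=C(C(=O)c1c(-c2ccc(OCOC)cc2)ccc(CO[Si](C)(C)C(C)(C)C)c1C#Cc1ccc(OCOC)cc1)c1ccc(OCOC)cc1
F7 | step 8 | 1-(methoxymethoxy)-4-[(phenylsulfonyl)methyl]benzene | COCOc1ccc(CS(=O)(=O)c2ccccc2)cc1
F8 | step 8 | {[4-(methoxymethoxy)phenyl](phenylsulfonyl)methyl}lithium | [Li]C(c1ccc(OCOC)cc1)S(=O)(=O)c1ccccc1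
F9 | step 8 | 1-ArA-2-[4-(methoxymethoxy)phenyl]-2-(phenylsulfonyl)ethanol (racemic, diastereomer mixture) | OC(C(c1ccc(OCOC)cc1)S(=O)(=O)c1ccccc1)c1c(-c2ccc(OCOC)cc2)ccc(CO[Si](C)(C)C(C)(C)C)c1C#Cc1ccc(OCOC)cc1
F10 | step 8 | 1-ArA-2-[4-(methoxymethoxy)phenyl]-2-(phenylsulfonyl)ethanone (racemic) | O=C(C(c1ccc(OCOC)cc1)S(=O)(=O)c1ccccc1)c1c(-c2ccc(OCOC)cc2)ccc(CO[Si](C)(C)C(C)(C)C)c1C#Cc1ccc(OCOC)cc1
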